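The seven-membered ring B is numbered from the spiro carbon (C5, then C6 = CH2, C7/C8 = CHMe, C9 = CHOH, C9a on arene ring A), and the route cuts C5–C6 and C9–C9a. This leaves a biaryl whose C9a and C5 (the para carbon of a latent 2,6-dimethoxyphenol, dienone ring C) are 1,3-related nucleophilic sites, and a chiral C4 chain with two electrophilic ends. The key step is a one-flask (3+4) annulation of bromobiaryl phenol 11 with (2S,3S)-4-iodo-2,3-dimethylbutanal 7. Aryllithium addition sets C9 (Felkin–Anh), then ipso-alkylation of the phenoxide closes ring B and dearomatises ring C to the symmetric spirodienone, whose spiro carbon is not stereogenic.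

Key step: step 6

Assumption: (S)-4-methyldihydrofuran-2(3H)-one (1) is bought as the single enantiomer.

Step 1
Reactants: 1 (S)-4-methyldihydrofuran-2(3H)-one
Product: 3 (3S,4S)-3,4-dimethyldihydrofuran-2(3H)-one, via lithium enolate 2 (not isolated)
Conditions: LiN(i-Pr)2, THF, −78 °C; MeI, −78 °C
Reagents that add atoms: iodomethane CI
Why: Kinetic alkylation of a γ-lactone enolate, in which iodomethane should approach the planar enolate on the face away from the C4 methyl group, so that C3 is set trans to C4 and the (3S,4S) lactone results while C4 is untouched.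

Step 2
Reactants: 3 (3S,4S)-3,4-dimethyldihydrofuran-2(3H)-one
Product: 5 methyl (2S,3S)-4-iodo-2,3-dimethylbutanoate, via trimethylsilyl ester 4 (not isolated)
Conditions: Me3SiI, CH2Cl2, 25–40 °C; then MeOH, 25 °C
Reagents that add atoms: iodotrimethylsilane C[Si](C)(C)I; methanol CO
Why: Lactone-to-ω-iodo ester opening, in which O-silylation by Me3SiI lets iodide cleave the alkyl–oxygen bond at the primary C5 by an SN2 reaction that touches neither stereocentre, and methanol with the HI formed in the flask converts the silyl ester into the methyl ester.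

Step 3
Reactants: 5 methyl (2S,3S)-4-iodo-2,3-dimethylbutanoate
Product: 7 (2S,3S)-4-iodo-2,3-dimethylbutanal, via aluminium hemiacetal 6 (not isolated)
Conditions: i-Bu2AlH (1.05 equiv), CH2Cl2, −78 °C; MeOH, then aqueous potassium sodium tartrate, 0 °C
Reagents that add atoms: none
Why: Partial ester reduction with i-Bu2AlH, in which the tetrahedral aluminium hemiacetal is stable at −78 °C and collapses to the aldehyde only on work-up, the primary iodide is inert to the hydride, and a cold near-neutral work-up should keep the α-stereocentre (7 is used at once without chromatography).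

Step 4
Reactants: 8 5-bromo-1,2,3-trimethoxybenzene
Product: 9 1-bromo-2-iodo-3,4,5-trimethoxybenzene
Conditions: N-iodosuccinimide, CF3CO2H (cat.), MeCN, 25 °C
Reagents that add atoms: N-iodosuccinimide O=C1CCC(=O)N1I
Why: Electrophilic aromatic iodination, in which the two free positions of 8 are equivalent and each is ortho and para to a methoxy group, so mono-iodination next to bromine should give one isomer.

Step 5
Reactants: 9 1-bromo-2-iodo-3,4,5-trimethoxybenzene; 10 2,6-dimethoxy-4-(4,4,5,5-tetramethyl-1,3,2-dioxaborolan-2-yl)phenol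
Product: 11 2'-bromo-3,4',5,5',6'-pentamethoxy-[1,1'-biphenyl]-4-ol
Conditions: Pd(PPh3)4 (5 mol %), K2CO3, 1,4-dioxane/H2O (4:1), 85 °C
Reagents that add atoms: none
Why: Suzuki–Miyaura coupling, in which oxidative addition should occur at the C–I bond much faster than at the C–Br bond, so the phenol ring enters between Br and OMe and the bromide is kept for step 6.

Step 6
Reactants: 11 2'-bromo-3,4',5,5',6'-pentamethoxy-[1,1'-biphenyl]-4-ol; 7 (2S,3S)-4-iodo-2,3-dimethylbutanal
Product: 17 (7R,8S,9R)-9-hydroxy-2,3,3',4,5'-pentamethoxy-7,8-dimethyl-6,7,8,9-tetrahydrospiro[benzo[7]annulene-5,1'-cyclohexa[2,5]dien]-4'-one (CNP0288561.1), via dilithiated biaryl 12 (not isolated), via dilithium alkoxide adduct 13 (not isolated), via bis(triethylsilyl) ether 14 (not isolated), via cesium phenoxide 15 (not isolated), via silyl-protected spirodienone 16 (not isolated)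
Conditions: MeLi (1.0 equiv) then t-BuLi (2.0 equiv), THF, −78 °C; 7, −78 °C; Et3SiCl (2.3 equiv), −78 to 0 °C; Cs2CO3, DMF/H2O (10:1), 0.01 M, 25–60 °C; HF·pyridine, 0 to 25 °C
Reagents that add atoms: none
Why: Br–Li exchange on the lithium phenoxide of 11 gives aryllithium 12, which should add to the aldehyde of 7 (C9–C9a bond) faster than it touches the primary iodide; silylation of both oxygens (14) masks the C9 alkoxide so that it cannot close a tetrahydrofuran onto C6, Cs2CO3 in wet DMF then cleaves only the aryl silyl ether, and the para carbon of phenoxide 15 displaces iodide in an intramolecular SN2 reaction (C5–C6 bond) with loss of aromaticity, after which HF·pyridine frees the C9 hydroxyl. The closest known reaction types are aryllithium addition to an α-branched aldehyde and the alkylative dearomatisation of para-substituted phenoxides with a tethered alkyl halide (Ar1-type ipso participation), which gives spirocyclohexadienones. One ring is closed, the seven-membered ring B, in a 7-exo-tet mode by the ipso carbon of the phenoxide. The only new stereocentre, C9, is set in the addition by Felkin–Anh control from the methyl-bearing C8 of 7 (attack anti to the branched C7 substituent), which should give the 9R,8S ring-trans relationship; C7 and C8 come unchanged from 7, and C5 is not stereogenic because ring C is symmetric. The step needs C- and not O-alkylation and para and not ortho attack: within the molecule neither the phenoxide oxygen nor the methoxy-blocked ortho carbons can reach C6, the twisted biaryl axis holds the p-lobe of the para carbon over the side chain, and high dilution suppresses intermolecular O-alkylation.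

Compound list
1 | (S)-4-methyldihydrofuran-2(3H)-one | C[C@@H]1COC(=O)C1 | starting material
2 | lithium (4S)-4-methyl-4,5-dihydrofuran-2-olate | C[C@@H]1COC(O[Li])=C1 | intermediate
3 | (3S,4S)-3,4-dimethyldihydrofuran-2(3H)-one | C[C@@H]1COC(=O)[C@H]1C | intermediate
4 | trimethylsilyl (2S,3S)-4-iodo-2,3-dimethylbutanoate | IC[C@@H](C)[C@H](C)C(=O)O[Si](C)(C)C | intermediate
5 | methyl (2S,3S)-4-iodo-2,3-dimethylbutanoate | IC[C@@H](C)[C@H](C)C(=O)OC | intermediate
6 | [(2S,3S)-4-iodo-1-methoxy-2,3-dimethylbutoxy]bis(2-methylpropyl)alumane | IC[C@@H](C)[C@H](C)C(OC)O[Al](CC(C)C)CC(C)C | intermediate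
7 | (2S,3S)-4-iodo-2,3-dimethylbutanal | IC[C@@H](C)[C@H](C)C=O | intermediate
8 | 5-bromo-1,2,3-trimethoxybenzene | COc1cc(Br)cc(OC)c1OC | starting material
9 | 1-bromo-2-iodo-3,4,5-trimethoxybenzene | COc1cc(Br)c(I)c(OC)c1OC | intermediate
10 | 2,6-dimethoxy-4-(4,4,5,5-tetramethyl-1,3,2-dioxaborolan-2-yl)phenol | COc1cc(cc(OC)c1O)B1OC(C)(C)C(C)(C)O1 | starting material
11 | 2'-bromo-3,4',5,5',6'-pentamethoxy-[1,1'-biphenyl]-4-ol | COc1cc(cc(OC)c1O)-c1c(Br)cc(OC)c(OC)c1OC | intermediate
12 | lithium 2'-lithio-3,4',5,5',6'-pentamethoxy-[1,1'-biphenyl]-4-olate | COc1cc(cc(OC)c1O[Li])-c1c([Li])cc(OC)c(OC)c1OC | intermediate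
13 | dilithium salt of (1R,2S,3S)-1-[2-(4-hydroxy-3,5-dimethoxyphenyl)-3,4,5-trimethoxyphenyl]-4-iodo-2,3-dimethylbutan-1-ol | IC[C@@H](C)[C@H](C)[C@@H](O[Li])c1cc(OC)c(OC)c(OC)c1-c1cc(OC)c(O[Li])c(OC)c1 | intermediate
14 | bis(triethylsilyl) ether of (1R,2S,3S)-1-[2-(4-hydroxy-3,5-dimethoxyphenyl)-3,4,5-trimethoxyphenyl]-4-iodo-2,3-dimethylbutan-1-ol | IC[C@@H](C)[C@H](C)[C@@H](O[Si](CC)(CC)CC)c1cc(OC)c(OC)c(OC)c1-c1cc(OC)c(O[Si](CC)(CC)CC)c(OC)c1 | intermediate
15 | cesium 4-{6-[(1R,2S,3S)-4-iodo-2,3-dimethyl-1-[(triethylsilyl)oxy]butyl]-2,3,4-trimethoxyphenyl}-2,6-dimethoxyphenolate | IC[C@@H](C)[C@H](C)[C@@H](O[Si](CC)(CC)CC)c1cc(OC)c(OC)c(OC)c1-c1cc(OC)c([O-])c(OC)c1.[Cs+] | intermediate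
16 | (7R,8S,9R)-2,3,3',4,5'-pentamethoxy-7,8-dimethyl-9-[(triethylsilyl)oxy]-6,7,8,9-tetrahydrospiro[benzo[7]annulene-5,1'-cyclohexa[2,5]dien]-4'-one | COC1=CC2(C=C(OC)C1=O)C[C@@H](C)[C@H](C)[C@@H](O[Si](CC)(CC)CC)c1cc(OC)c(OC)c(OC)c12 | intermediate
17 | (7R,8S,9R)-9-hydroxy-2,3,3',4,5'-pentamethoxy-7,8-dimethyl-6,7,8,9-tetrahydrospiro[benzo[7]annulene-5,1'-cyclohexa[2,5]dien]-4'-one (CNP0288561.1) | COC1=CC2(C=C(OC)C1=O)C[C@@H](C)[C@H](C)[C@@H](O)c1cc(OC)c(OC)c(OC)c12 | target

Total step count: 6. Longest linear sequence: 4 steps (steps 1, 2, 3 and 6; steps 4 and 5 form the second branch).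

Steps most likely to fail

Step 6. Three processes may go wrong:
- Poor facial selectivity in the carbonyl addition.
- The seven-membered ring closure losing to intermolecular O-alkylation or to E2 elimination of the iodide.
- Premature loss of the C9 silyl group, followed by tetrahydrofuran closure.

The fallback closes ring B at the biaryl bond by phenolic oxidative coupling instead. It sets out from 7. Commercial 3,4,5-trimethoxyphenylmagnesium bromide (COc1cc([Mg]Br)cc(OC)c1OC; THF, −78 °C) should add under the same Felkin–Anh control to give the bromomagnesium alkoxide F1. This is silylated in the flask (Et3SiCl, imidazole) to the silyl ether iodide F2. Zinc insertion (Zn, LiCl, THF, 40 °C) gives the alkylzinc iodide F3. Negishi coupling with commercial 4-bromo-2,6-dimethoxyphenol (COc1cc(Br)cc(OC)c1O; Pd(OAc)2, SPhos, THF) gives the diarylbutane phenol F4. Oxidation with PhI(OAc)2 in CF3CH2OH (−20 °C) should then let the ring A carbon ortho to the side chain attack the para carbon of the oxidised phenol, with the C9 oxygen kept silylated so that it cannot trap the cation. This gives 16, where the fallback comes back to the route; HF·pyridine as in the last stage of step 6 then gives 17.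

Step 5. Oxidative addition may lose its preference for the hindered, doubly ortho-substituted C–I bond so that the C–Br bond also couples, and the electron-rich boronate may protodeboronate at 85 °C. The fallback is a room-temperature Negishi coupling and sets out from 9. Commercial 4-bromo-2,6-dimethoxyphenol is treated with MeLi and then t-BuLi (THF, −78 °C) to give the dilithiated phenol F5, and ZnCl2 converts this into the arylzinc chloride F6. Coupling of F6 with 9 (Pd(PPh3)4, THF, 25 °C) should take place only at C–I and, after aqueous NH4Cl work-up, comes back to the route at 11.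

Step 3. The reduction may run past the aldehyde, after which the iodo alcohol closes to a tetrahydrofuran, and the α-stereocentre may epimerise during work-up. The fallback sets out from 3. Aminolysis with MeNHOMe·HCl and AlMe3 (CH2Cl2, 0 °C) gives the hydroxy Weinreb amide F7. Iodination (I2, PPh3, imidazole, CH2Cl2, 0 °C) gives the iodo Weinreb amide F8, which is used at once. Reduction with i-Bu2AlH (THF, −78 °C) should stop at the aldehyde oxidation level and comes back to the route at 7.

Further compounds
F1 | step 6 | bromomagnesium (1R,2S,3S)-4-iodo-2,3-dimethyl-1-(3,4,5-trimethoxyphenyl)butan-1-olate | IC[C@@H](C)[C@H](C)[C@@H](O[Mg]Br)c1cc(OC)c(OC)c(OC)c1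
F2 | step 6 | triethyl{[(1R,2S,3S)-4-iodo-2,3-dimethyl-1-(3,4,5-trimethoxyphenyl)butyl]oxy}silane | IC[C@@H](C)[C@H](C)[C@@H](O[Si](CC)(CC)CC)c1cc(OC)c(OC)c(OC)c1
F3 | step 6 | {(2S,3S,4R)-2,3-dimethyl-4-[(triethylsilyl)oxy]-4-(3,4,5-trimethoxyphenyl)butyl}zinc iodide | I[Zn]C[C@@H](C)[C@H](C)[C@@H](O[Si](CC)(CC)CC)c1cc(OC)c(OC)c(OC)c1
F4 | step 6 | 4-{(2R,3S,4R)-2,3-dimethyl-4-[(triethylsilyl)oxy]-4-(3,4,5-trimethoxyphenyl)butyl}-2,6-dimethoxyphenol | COc1cc(C[C@@H](C)[C@H](C)[C@@H](O[Si](CC)(CC)CC)c2cc(OC)c(OC)c(OC)c2)cc(OC)c1O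
F5 | step 5 | lithium 4-lithio-2,6-dimethoxyphenolate | COc1cc([Li])cc(OC)c1O[Li]
F6 | step 5 | lithium 4-(chlorozincio)-2,6-dimethoxyphenolate | COc1cc([Zn]Cl)cc(OC)c1O[Li]
F7 | step 3 | (2S,3S)-4-hydroxy-N-methoxy-N,2,3-trimethylbutanamide | OC[C@@H](C)[C@H](C)C(=O)N(C)OC
F8 | step 3 | (2S,3S)-4-iodo-N-methoxy-N,2,3-trimethylbutanamide | IC[C@@H](C)[C@H](C)C(=O)N(C)OC
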